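All runs are calculated for an exercise; scatter was added.

**Five questions.** I had 5 questions: the share of target in all product (the selectivity to target) in 4 flasks, and which flask comes out highest.

| flask | solid substrate | temperature | remark | time |
|---|---|---|---|---|
| ash | 10 mM | 115 °C | run made earlier |  |
| Thursday's | 20 mM | 115 °C |  | 6.0 min |
| Wednesday's | 20 mM | 85 °C |  | 6.0 min |
| Friday's | 20 mM | 130 °C |  | 6.0 min |
| Saturday's | 20 mM | 100 °C |  | 6.0 min |

ash run (percent of the solid substrate charged)

| time / s | target / % | isomer of the product / % | over-reaction product / % |
|---|---|---|---|
| 10.0 | 0 | 0.2 | 0 |
| 15.0 | 0 | 0.6 | 1.2 |
| 25.0 | 2.5 | 1.1 | 0 |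
| 40.0 | 5.6 | 3.3 | 1.4 |
| 60.0 | 11.2 | 7.6 | 4.0 |
| 120 | 17.2 | 18.0 | 15.2 |

(each reading ± 0.5 percentage points)

* the flask that comes out highest in share of target in all that became target or isomer of the product or over-reaction product, or "all alike" when all lie within 1.5 percentage points (Thursday's / Wednesday's / Friday's / Saturday's / all alike)
* share of target in all that became target or isomer of the product or over-reaction product, Thursday's
* share of target in all that became target or isomer of the product or over-reaction product, Wednesday's
* share of target in all that became target or isomer of the product or over-reaction product, Friday's
* share of target in all that became target or isomer of the product or over-reaction product, Saturday's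

- as a solid, counted per litre of solution: solid substrate
- at the start none of the solid substrate is in solution
- what has only dissolved of solid substrate counts as not reacted
- the earlier runs do not show what temperature does; that part of a forecast is a guess

**Main step.** I built the share up one process at a time. With the main step alone, what reacts stands as target, and the share is 100 %.

**Side branch.** Next came the isomer of the product. I counted target plus over-reaction product as the target path, and at 120 s the ash run read 64.3% of its product there, so I took my estimate of the share down to that reading.

**Target loss.** Between 60.0 s and 120 s the ash run's over-reaction product rose 11 percentage points while its target averaged 14.2%. These readings gave 76.1 s. This is the target lifetime: target standing divided by the over-reaction product it yields per second. I set the run time over this lifetime as the loss number; on a steady feed, where it crosses one, control passes from making target to losing it. For Thursday's flask it was 4.73. A steady feed then keeps 20.9% of the target path as target, so I reckoned a share of 13.5%.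

**The rest.** None of the solid substrate is in solution at the start, and at 15.0 s the ash run read 0% target. I still treated the feed as steady. The ash run shows one temperature, so I reckoned no other flask.

**The forecast.** It gave Thursday's 9%, below my figure, Wednesday's 50%, Saturday's 28% and Friday's 3%, and it named Wednesday's: “The coolest flask is highest”.

**The result.** Wednesday's came highest at 64.0%, above the forecast; Saturday's gave 39.6%, Thursday's 10.6% and Friday's 1.51%.

    starting material → intermediate (k = 0.00270 /s, Ea = 109 kJ/mol)
    intermediate ⇌ isomer of the product (K = 2.20, k = 0.00350 /s, Ea = 101 kJ/mol, ΔH = −11.0 kJ/mol)
    intermediate ⇌ target (K = 1.90, k = 0.00890 /s, Ea = 91.0 kJ/mol, ΔH = −23.0 kJ/mol)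
    solid substrate ⇌ starting material, rate k4*(cs4 - [starting material]) while solid is left; crystals form when [starting material] > cs4 (solubility = 13.0 mM, k = 0.0680 /s)
    target → over-reaction product (k = 0.00400 /s, Ea = 98.0 kJ/mol)
    (constants at 100 °C)

**Lifetime again.** Reckoned from the rise of over-reaction product between 3.00 min and 6.00 min, Thursday's target lifetime was 73.7 s, beside the 76.1 s read from the ash run, while Wednesday's was 16.0 min, longer than its 6.0 min run, a loss number of 0.375. Saturday's was 3.99 min, shorter than its own 6.0 min run, so the lifetime reckoned this way stood 4.01 times longer in Wednesday's than in Saturday's.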